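# Synthesis design for the daucane ester 25 (CNP0301380.2)

## The problem

The target 25 is a trans-fused hydroazulene. In daucane numbering, the five-membered ring A (C1–C5) and the seven-membered ring B (C1, C5–C10) share the C1–C5 bond; C1 is a methyl-bearing quaternary carbon, C5 a methine whose hydrogen lies anti to that methyl.

Four contiguous stereocentres must be set: C1 (S), C5 (S), the tertiary isopropyl carbinol C4 (R, hydroxyl cis to the C1 methyl and to C6) and the ester-bearing C6 (S). Nothing else in the molecule is stereogenic, so C1 has to control C5, C5 has to control C4, and the C4 hydroxyl together with C1 has to control C6.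

Ring B carries a trisubstituted C8=C9 alkene conjugated to a C10 ketone that sits directly on the quaternary carbon. Three groups are fragile:
- the 4-methoxybenzoate, towards nucleophiles and base;
- the tertiary C4 carbinol, towards acid (dehydration);
- the C6 acyloxy group once the enone exists, because deprotonation at C7 opens a vinylogous E1cB loss of 4-methoxybenzoate.

The enone should therefore appear last and under neutral conditions.

The feature that makes the key step possible is the position of C5. It lies between the two oxygenated carbons C4 and C6 and is bonded to C1. If C4 is written as a ketone and C6 as an ester carbon, C5 is the central carbon of a β-keto ester and can become a metal carbenoid. C1, reached from C5 through C4, C3 and C2, then carries exactly one hydrogen in an open-chain precursor whose stereocentre can be bought.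

## Retrosynthesis

**C10 oxidation level and C8=C9 (25 ⇒ 24 ⇒ 23).** The enone 25 is traced to the allylic alcohol 24, and the C8=C9 double bond of 24 is cut to give the monocyclic diene 23. A metathesis closure forms the alkene exactly where the target has it. The neighbouring cut at C9–C10 (carbonyl-ene or aldol closure) would leave an exocyclic or β,γ alkene that must be moved into conjugation with base past the C6 ester. The precursor 23 has one ring less. The forward reaction must join a vinyl group to a 1,1-disubstituted alkene in a seven-membered ring trans-fused to ring A, and a mild oxidation must follow.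

**C9–C10 (23 ⇒ 21 + 22).** The vinyl carbinol of 23 is cut between C9 and C10 into aldehyde 21 and vinylmagnesium bromide 22. The aldehyde sits on a quaternary carbon, cannot enolise, and is far more electrophilic than the aryl ester. The C10 configuration is irrelevant. Aldehyde 21 goes back through alcohol 20 to silyl ether 19, so C10 travels as a protected hydroxymethyl group through the whole sequence.

**Ester C–O (19 ⇒ 17 + 18).** The 4-methoxybenzoate is cut to diol 17 and acid chloride 18. Installing the ester before ring B is built lets it protect O6, and no extra protecting group is needed. The forward step must distinguish the secondary C6 hydroxyl from the tertiary C4 hydroxyl, which sterics ensure.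

**C6–C7 (17 ⇒ 15 + 16).** Cutting C6–C7 gives the β-hydroxy aldehyde 15 and 3-bromo-2-methylprop-1-ene 16. This cut is preferred to reduction of a C6 ketone, because hydride delivery directed by the C4 hydroxyl would lead to the wrong C6 epimer. Addition to the aldehyde chelated by that hydroxyl leads to the right one. The precursor is ring A alone with all three ring stereocentres in place.

**C4–isopropyl (15 ⇒ 14 ⇒ 13 ⇒ 11 + 12).** Aldehyde 15 comes from diol 14, which is the desilylated form of 13. Cutting the C4–isopropyl bond of 13 gives ketone 11 and 2-bromopropane 12. The adjacent C5 arm shields one face of the cyclopentanone, so the nucleophile enters trans to it. The forward reaction must add a secondary alkyl group to a hindered, enolisable ketone, which calls for an organocerium reagent.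

**Redox adjustment of the β-keto ester (11 ⇒ 10 ⇒ 9 ⇒ 8 ⇒ 7).** Ketone 11 is reached from the β-keto ester 7 through hydroxy ester 8, diol 9 and the primary triethylsilyl ether 10. The labile C5 centre of 7 is not trusted to settle by the small size difference between a methyl and a silyloxymethyl group. Instead it is fixed in 8 by a dynamic kinetic hydrogenation with a chiral ruthenium diphosphine catalyst, whose preference coincides with that of the substrate. No carbon–carbon bond is cut here; the sequence only exchanges the oxidation levels of C4 and C6.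

**C1–C5 (7 ⇒ 6), the key cut.** Ring A of 7 is opened at C1–C5 to the acyclic α-diazo β-keto ester 6. Against the neighbouring cuts (C4–C5 by Dieckmann closure, or C1–C2 by alkylation), this is the only one that creates the quaternary centre from a purchasable tertiary stereocentre with retention. The precursor is acyclic and has a single stereocentre. The forward reaction must insert the C5 carbenoid into the tertiary C1–H bond in preference to the C10–H bonds next to oxygen.

**Chain assembly (6 ⇒ 5 ⇒ 3 + 4; 3 ⇒ 2 ⇒ 1).** The diazo group of 6 comes from β-keto ester 5. The C2–C3 bond of 5 is cut to iodide 3 and methyl acetoacetate 4 (dianion alkylation). Iodide 3 derives from bromide 2 and this from commercial (R)-3-bromo-2-methylpropan-1-ol 1, which supplies C1 with its hydrogen, its methyl group and the C10 oxygen.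

## Roads not taken

**Alternative 1:** The cut is C1–C10, made together with the C8–C9 bond of a ketene. In the forward direction the cis-cyclopropyl diazoketone A1 is treated with AgO2CPh (monovalent silver) and Et3N. Wolff rearrangement gives a ketene, and a Cope rearrangement of the resulting divinylcyclopropane opens the three-membered ring to the bicyclic dienone A2.
- Merits: ring B, the quaternary C1 and the C8=C9–C10=O unit with its methyl group arrive in one strain-driven operation. From a ring A cyclopentene to the bicycle this is clearly shorter than steps 12 to 18 of the chosen plan.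
- Weak points: A1 needs an enantiopure, cis-configured, fully substituted cyclopropane on a tetrasubstituted cyclopentene, and C4 must be set beforehand without help from C5, which is sp2. The C1 methyl is the inward substituent of the rearranging alkene and slows the boat transition state. After the key step, C5=C6 of A2 must be hydrated with hydrogen at C5 and oxygen at C6, both on the face that carries the isopropyl group and in the presence of the enone; hydroboration would reduce the ketone and the facial preference is adverse.
- Comparison: Alternative 1 is better in ring-forming economy. The chosen plan sets against this that every stereocentre is relayed from a purchased one, that C5–H and C6–O are never made by functionalising an alkene, and that the enone is formed last.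

**Alternative 2:** The cut removes both exocyclic bonds of ring A, C1–C10 and C5–C6, from a purchased cyclopentenone. With Cu(OTf)2 (divalent copper precatalyst) and a chiral sulfonate-bearing N-heterocyclic carbene, the vinylaluminum reagent A4 adds to 3-methylcyclopent-2-en-1-one A3, and the aluminum enolate is trapped by acetaldehyde A5 to give A6.
- Merits: one catalytic step from commodity chemicals gives ring A with C1 and C5 set, where the chosen plan needs five steps to reach 7. The silylvinyl group is a masked C10 carbonyl. In reaching a stereodefined ring A this route is better.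
- Weak points: enantioselective formation of a quaternary centre on a five-membered enone is the hardest case of this reaction class. The carbinol centre from the aldol trapping is poorly controlled, and A6 is a β-hydroxy ketone prone to retro-aldol cleavage. Acetaldehyde brings C7 as an unfunctionalised methyl group. To attach C8 it must become an enolate carbon, which requires C6 as a ketone; this erases the C6 centre and places a 1,3-dicarbonyl between C4 and C6 just when isopropyl must be added to C4.
- Comparison: the chosen plan buys its absolute configuration instead of depending on an enantiomeric excess. It also keeps C6 at the carboxyl level, so that C7–C9 are attached by an aldehyde allylation that sets C6 at the same time.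

**Alternative 3:** The cut removes both bonds from C5 to ring B carbons of an arene, C1–C5 and C5–C6. The diazoketone A7, with Cu(MeCN)4PF6 (monovalent copper) and a chiral bis(oxazoline), cyclopropanates the arene bond; the norcaradiene opens to the dihydroazulenone A8.
- Merits: both rings, all ten ring carbons, the C8 methyl and the C10 oxygen come from a flat aromatic in one step. It is by far the shortest access to the skeleton, and it forms the same C1–C5 bond as the chosen plan.
- Weak points: C1 emerges sp2, so the quaternary methyl must be introduced later by alkylation next to the unveiled C10 ketone, trans to C5, on a polyene enolate with several nucleophilic positions. The only stereocentre of A8, C5, is α to the C4 ketone and part of a cycloheptatriene open to 1,5-hydrogen shifts. The carbene must choose the unsubstituted ortho bond over the methoxy-bearing one. Three ring alkenes must then be told apart.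
- Comparison: Alternative 3 is better in step count to the bicycle. The chosen plan offers a quaternary centre secured at the outset with full fidelity, each later centre controlled by its neighbour, and no polyene to differentiate.

Key step: step 5

Remark: daucane numbering is used for all intermediates. Compounds 23 and 24 are carried as C10 epimer mixtures, since C10 becomes the ketone. The sense of induction of (R)-BINAP in step 6 is assigned by analogy with simple 2-oxocyclopentanecarboxylates.

## Route

Step 1
Reactants: 1 (2R)-3-bromo-2-methylpropan-1-ol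
Product: 2 [(2R)-3-bromo-2-methylpropoxy](tert-butyl)diphenylsilane
Conditions: TBDPSCl, imidazole, DMF, 0 °C to rt
Reagents that add atoms: tert-butyl(chloro)diphenylsilane, CC(C)(C)[Si](Cl)(c1ccccc1)c1ccccc1
Why: Silylation of a primary alcohol that leaves the stereocentre untouched; the bulky, robust silyl ether is chosen because it must pass the carbenoid step and screen the C10 hydrogens.

Step 2
Reactants: 2 [(2R)-3-bromo-2-methylpropoxy](tert-butyl)diphenylsilane
Product: 3 tert-butyl{[(2R)-3-iodo-2-methylpropyl]oxy}diphenylsilane
Conditions: NaI, acetone, reflux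
Reagents that add atoms: sodium iodide, [Na+].[I-]
Why: Finkelstein exchange (SN2 at the primary carbon, driven by precipitation of NaBr); the iodide is needed because a β-branched bromide reacts too slowly with the dianion of step 3.

Step 3
Reactants: 3 tert-butyl{[(2R)-3-iodo-2-methylpropyl]oxy}diphenylsilane; 4 methyl acetoacetate
Product: 5 methyl (6S)-7-[(tert-butyldiphenylsilyl)oxy]-6-methyl-3-oxoheptanoate
Conditions: 4, NaH, THF, 0 °C; n-BuLi, 0 °C; 3, 0 °C to rt; aq. NH4Cl
Reagents that add atoms: none
Why: Weiler dianion alkylation: the more basic terminal carbanion of the acetoacetate dianion alone displaces iodide (SN2), so the chain grows at the γ-carbon; the stereocentre is one carbon away from the reacting centre and is not touched.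

Step 4
Reactants: 5 methyl (6S)-7-[(tert-butyldiphenylsilyl)oxy]-6-methyl-3-oxoheptanoate
Product: 6 methyl (6S)-7-[(tert-butyldiphenylsilyl)oxy]-2-diazo-6-methyl-3-oxoheptanoate
Conditions: 4-acetamidobenzenesulfonyl azide, Et3N, MeCN, 0 °C to rt
Reagents that add atoms: 4-acetamidobenzenesulfonyl azide, CC(=O)Nc1ccc(cc1)S(=O)(=O)N=[N+]=[N-]
Why: Regitz diazo transfer to the doubly activated methylene of a β-keto ester; the silyl ether and the remote stereocentre are inert to the mild base.

Step 5
Reactants: 6 methyl (6S)-7-[(tert-butyldiphenylsilyl)oxy]-2-diazo-6-methyl-3-oxoheptanoate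
Product: 7 methyl (1R,2S)-2-{[(tert-butyldiphenylsilyl)oxy]methyl}-2-methyl-5-oxocyclopentane-1-carboxylate (ester cis to the methyl group, trans to the silyloxymethyl arm)
Conditions: Rh2(OAc)4 (1 mol %), CH2Cl2, rt, slow addition of 6
Reagents that add atoms: none
Why: Rh2(OAc)4 (divalent rhodium) is attacked by the diazo carbon of 6, N2 leaves, and the electrophilic rhodium carbenoid at C5 inserts into the C1–H bond through a concerted three-centre transition state with hydride-transfer character. The closest known reaction type is the cyclopentanone synthesis by dirhodium-catalysed 1,5 C–H insertion of α-diazo β-keto esters, which is established for tertiary and stereogenic C–H bonds. Ring A closes through a chair-like six-membered array (C5, C4, C3, C2, C1 and the migrating hydrogen), which is why the five-membered ring forms in preference to four- or six-membered ones. C1 is set by retention: the new C–C bond forms on the face from which hydrogen departs, so the purchased centre of 1 becomes the quaternary (S)-centre without loss of enantiopurity. C5 is also created, but it is the acidic carbon of a β-keto ester; it is not relied on here and is fixed in step 6. The selectivity needed is for the single tertiary C1–H bond over the C10–H bonds next to oxygen (six-membered closure), the methyl C–H bonds and bimolecular carbenoid decay. It is secured by the ring-size preference, by the tertiary nature of the C1–H bond, by the bulky tert-butyldiphenylsilyl group that screens the C10 hydrogens and engages the oxygen lone pairs, and by slow addition that keeps the diazo concentration low. The substrate has no O–H, N–H or alkene that could divert the carbenoid.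

Step 6
Reactants: 7 methyl (1R,2S)-2-{[(tert-butyldiphenylsilyl)oxy]methyl}-2-methyl-5-oxocyclopentane-1-carboxylate
Product: 8 methyl (1R,2S,5R)-2-{[(tert-butyldiphenylsilyl)oxy]methyl}-5-hydroxy-2-methylcyclopentane-1-carboxylate (hydroxyl trans to the ester)
Conditions: H2 (100 atm), RuCl2[(R)-BINAP](dmf)n (1 mol %), CH2Cl2, 50 °C
Reagents that add atoms: none
Why: Noyori hydrogenation of an α-substituted β-keto ester with dynamic kinetic resolution: the C5 epimers of 7 interconvert through the enol faster than they are reduced, and the chelated divalent ruthenium catalyst should hydrogenate only the epimer with the ester cis to the C1 methyl, giving the anti hydroxy ester. Catalyst preference and substrate bias (ester away from the larger silyloxymethyl arm, hydride past the smaller methyl) point the same way, so C5 is fixed as required; the C4 carbinol centre is transient.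

Step 7
Reactants: 8 methyl (1R,2S,5R)-2-{[(tert-butyldiphenylsilyl)oxy]methyl}-5-hydroxy-2-methylcyclopentane-1-carboxylate
Product: 9 (1R,2S,3S)-3-{[(tert-butyldiphenylsilyl)oxy]methyl}-2-(hydroxymethyl)-3-methylcyclopentan-1-ol
Conditions: LiBH4, THF, MeOH (1 equiv), 0 °C to rt
Reagents that add atoms: none
Why: Hydroxyl-assisted reduction of the ester to the primary alcohol by a mild hydride that does not attack the silyl ether; after this step no carbonyl group flanks C5, so its configuration is locked.

Step 8
Reactants: 9 (1R,2S,3S)-3-{[(tert-butyldiphenylsilyl)oxy]methyl}-2-(hydroxymethyl)-3-methylcyclopentan-1-ol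
Product: 10 (1R,2S,3S)-3-{[(tert-butyldiphenylsilyl)oxy]methyl}-3-methyl-2-{[(triethylsilyl)oxy]methyl}cyclopentan-1-ol
Conditions: TESCl (1.05 equiv), imidazole, CH2Cl2, −78 to −20 °C
Reagents that add atoms: chlorotriethylsilane, CC[Si](Cl)(CC)CC
Why: Rate-selective silylation of the unhindered primary hydroxyl over the secondary ring hydroxyl; the triethylsilyl group is chosen because dilute acid removes it later without touching the tert-butyldiphenylsilyl ether.

Step 9
Reactants: 10 (1R,2S,3S)-3-{[(tert-butyldiphenylsilyl)oxy]methyl}-3-methyl-2-{[(triethylsilyl)oxy]methyl}cyclopentan-1-ol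
Product: 11 (2S,3S)-3-{[(tert-butyldiphenylsilyl)oxy]methyl}-3-methyl-2-{[(triethylsilyl)oxy]methyl}cyclopentan-1-one
Conditions: Dess–Martin periodinane, NaHCO3, CH2Cl2, 0 °C to rt
Reagents that add atoms: none
Why: Dess–Martin oxidation of the secondary alcohol under buffered, non-basic conditions, so the β-silyloxy ketone neither eliminates nor epimerises at C5; the configuration present at C5 is also the more stable one.

Step 10
Reactants: 11 (2S,3S)-3-{[(tert-butyldiphenylsilyl)oxy]methyl}-3-methyl-2-{[(triethylsilyl)oxy]methyl}cyclopentan-1-one; 12 2-bromopropane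
Product: 14 (1R,2S,3S)-3-{[(tert-butyldiphenylsilyl)oxy]methyl}-2-(hydroxymethyl)-3-methyl-1-(propan-2-yl)cyclopentan-1-ol, via tertiary alcohol triethylsilyl ether 13 (not isolated)
Conditions: 12, Mg, THF; CeCl3, THF, −78 °C; 11, −78 to 0 °C; then 1 M HCl, THF, 0 °C to rt
Reagents that add atoms: none
Why: Imamoto organocerium 1,2-addition: transmetalation of the Grignard reagent from 12 to trivalent cerium suppresses enolisation and β-hydride reduction of the hindered ketone. The reagent approaches C4 anti to the adjacent C5 silyloxymethyl arm, which places isopropyl cis to H5 and the hydroxyl cis to C6 (4R); the acidic work-up then hydrolyses only the primary triethylsilyl ether of 13.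

Step 11
Reactants: 14 (1R,2S,3S)-3-{[(tert-butyldiphenylsilyl)oxy]methyl}-2-(hydroxymethyl)-3-methyl-1-(propan-2-yl)cyclopentan-1-ol
Product: 15 (1R,2S,5R)-2-{[(tert-butyldiphenylsilyl)oxy]methyl}-5-hydroxy-2-methyl-5-(propan-2-yl)cyclopentane-1-carbaldehyde
Conditions: Dess–Martin periodinane, NaHCO3, CH2Cl2, 0 °C
Reagents that add atoms: none
Why: Dess–Martin oxidation of the primary alcohol; the tertiary hydroxyl cannot be oxidised, and the neutral medium avoids retro-aldol cleavage, dehydration and C5 epimerisation of the β-hydroxy aldehyde, which is used at once.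

Step 12
Reactants: 15 (1R,2S,5R)-2-{[(tert-butyldiphenylsilyl)oxy]methyl}-5-hydroxy-2-methyl-5-(propan-2-yl)cyclopentane-1-carbaldehyde; 16 3-bromo-2-methylprop-1-ene
Product: 17 (1R,2S,3S)-3-{[(tert-butyldiphenylsilyl)oxy]methyl}-2-[(1S)-1-hydroxy-3-methylbut-3-en-1-yl]-3-methyl-1-(propan-2-yl)cyclopentan-1-ol
Conditions: indium powder, 16, THF/H2O (1:1), rt
Reagents that add atoms: none
Why: Barbier-type indium-mediated allylation in aqueous THF, which tolerates the free hydroxyl and is not basic enough for retro-aldol cleavage. The tertiary C4 hydroxyl and the aldehyde oxygen chelate indium in a six-membered ring cis-fused to ring A, so the 2-methylallyl group adds to the exposed Si face away from the ring; the Felkin–Anh analysis with C1 as the large substituent predicts the same 6S product.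

Step 13
Reactants: 17 (1R,2S,3S)-3-{[(tert-butyldiphenylsilyl)oxy]methyl}-2-[(1S)-1-hydroxy-3-methylbut-3-en-1-yl]-3-methyl-1-(propan-2-yl)cyclopentan-1-ol; 18 4-methoxybenzoyl chloride
Product: 19 (1S)-1-[(1S,2S,5R)-2-{[(tert-butyldiphenylsilyl)oxy]methyl}-5-hydroxy-2-methyl-5-(propan-2-yl)cyclopentyl]-3-methylbut-3-en-1-yl 4-methoxybenzoate
Conditions: 18, Et3N, DMAP, CH2Cl2, 0 °C to rt
Reagents that add atoms: none
Why: DMAP-catalysed acylation through the acylpyridinium ion; the secondary C6 hydroxyl reacts while the tertiary C4 hydroxyl next to isopropyl does not, so the ester of the target also protects O6.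

Step 14
Reactants: 19 (1S)-1-[(1S,2S,5R)-2-{[(tert-butyldiphenylsilyl)oxy]methyl}-5-hydroxy-2-methyl-5-(propan-2-yl)cyclopentyl]-3-methylbut-3-en-1-yl 4-methoxybenzoate
Product: 20 (1S)-1-[(1S,2S,5R)-5-hydroxy-2-(hydroxymethyl)-2-methyl-5-(propan-2-yl)cyclopentyl]-3-methylbut-3-en-1-yl 4-methoxybenzoate
Conditions: TBAF, AcOH, THF, rt to 40 °C
Reagents that add atoms: none
Why: Fluoride-induced cleavage of the silyl ether (strong Si–F bond); acetic acid buffering keeps the medium from becoming basic enough to cleave or migrate the 4-methoxybenzoate.

Step 15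
Reactants: 20 (1S)-1-[(1S,2S,5R)-5-hydroxy-2-(hydroxymethyl)-2-methyl-5-(propan-2-yl)cyclopentyl]-3-methylbut-3-en-1-yl 4-methoxybenzoate
Product: 21 (1S)-1-[(1S,2S,5R)-2-formyl-5-hydroxy-2-methyl-5-(propan-2-yl)cyclopentyl]-3-methylbut-3-en-1-yl 4-methoxybenzoate
Conditions: Dess–Martin periodinane, NaHCO3, CH2Cl2, rt
Reagents that add atoms: none
Why: Dess–Martin oxidation of the neopentyl primary alcohol; the aldehyde has no α-hydrogen and cannot enolise, and the tertiary hydroxyl is inert.

Step 16
Reactants: 21 (1S)-1-[(1S,2S,5R)-2-formyl-5-hydroxy-2-methyl-5-(propan-2-yl)cyclopentyl]-3-methylbut-3-en-1-yl 4-methoxybenzoate; 22 vinylmagnesium bromide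
Product: 23 (1S)-1-[(1S,2S,5R)-5-hydroxy-2-(1-hydroxyprop-2-en-1-yl)-2-methyl-5-(propan-2-yl)cyclopentyl]-3-methylbut-3-en-1-yl 4-methoxybenzoate (both epimers at C10)
Conditions: 22 (2.5 equiv), THF, −78 °C; aq. NH4Cl
Reagents that add atoms: none
Why: Grignard 1,2-addition to the aldehyde, which at −78 °C is far more electrophilic than the hindered, electron-rich aryl ester; one equivalent is consumed by the tertiary hydroxyl. The new C10 centre is formed without control, which is immaterial because it is oxidised in step 18.

Step 17
Reactants: 23 (1S)-1-[(1S,2S,5R)-5-hydroxy-2-(1-hydroxyprop-2-en-1-yl)-2-methyl-5-(propan-2-yl)cyclopentyl]-3-methylbut-3-en-1-yl 4-methoxybenzoate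
Product: 24 (3R,3aS,4S,8aS)-3,8-dihydroxy-6,8a-dimethyl-3-(propan-2-yl)-1,2,3,3a,4,5,8,8a-octahydroazulen-4-yl 4-methoxybenzoate (both epimers at C10, azulene position 8)
Conditions: second-generation Grubbs catalyst RuCl2(=CHPh)(H2IMes)(PCy3) (5 mol %), CH2Cl2 (0.005 M), 40 °C
Reagents that add atoms: none
Why: Ring-closing olefin metathesis: the catalyst loads at the monosubstituted vinyl group and the ruthenium alkylidene cyclises onto the 1,1-disubstituted alkene, releasing ethene and forming the trisubstituted C8=C9 bond exactly where the target has it. High dilution favours the seven-membered ring over dimers, and the ester and free hydroxyls are tolerated.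

Step 18
Reactants: 24 (3R,3aS,4S,8aS)-3,8-dihydroxy-6,8a-dimethyl-3-(propan-2-yl)-1,2,3,3a,4,5,8,8a-octahydroazulen-4-yl 4-methoxybenzoate
Product: 25 (3R,3aS,4S,8aS)-3-hydroxy-6,8a-dimethyl-8-oxo-3-(propan-2-yl)-1,2,3,3a,4,5,8,8a-octahydroazulen-4-yl 4-methoxybenzoate
Conditions: Dess–Martin periodinane, NaHCO3, CH2Cl2, 0 °C to rt
Reagents that add atoms: none
Why: Dess–Martin oxidation of the allylic alcohol to the enone under buffered neutral conditions, so no base meets the C6 acyloxy enone and vinylogous elimination of 4-methoxybenzoate is avoided; both C10 epimers converge on 25.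

## Compound list

1 | (2R)-3-bromo-2-methylpropan-1-ol | BrC[C@H](C)CO | starting material
2 | [(2R)-3-bromo-2-methylpropoxy](tert-butyl)diphenylsilane | BrC[C@H](C)CO[Si](c1ccccc1)(c1ccccc1)C(C)(C)C | intermediate
3 | tert-butyl{[(2R)-3-iodo-2-methylpropyl]oxy}diphenylsilane | IC[C@H](C)CO[Si](c1ccccc1)(c1ccccc1)C(C)(C)C | intermediate
4 | methyl acetoacetate (methyl 3-oxobutanoate) | COC(=O)CC(C)=O | starting material
5 | methyl (6S)-7-[(tert-butyldiphenylsilyl)oxy]-6-methyl-3-oxoheptanoate | COC(=O)CC(=O)CC[C@H](C)CO[Si](c1ccccc1)(c1ccccc1)C(C)(C)C | intermediate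
6 | methyl (6S)-7-[(tert-butyldiphenylsilyl)oxy]-2-diazo-6-methyl-3-oxoheptanoate | COC(=O)C(=[N+]=[N-])C(=O)CC[C@H](C)CO[Si](c1ccccc1)(c1ccccc1)C(C)(C)C | intermediate
7 | methyl (1R,2S)-2-{[(tert-butyldiphenylsilyl)oxy]methyl}-2-methyl-5-oxocyclopentane-1-carboxylate | COC(=O)[C@@H]1[C@@](C)(CO[Si](c2ccccc2)(c2ccccc2)C(C)(C)C)CCC1=O | intermediate
8 | methyl (1R,2S,5R)-2-{[(tert-butyldiphenylsilyl)oxy]methyl}-5-hydroxy-2-methylcyclopentane-1-carboxylate | COC(=O)[C@@H]1[C@@](C)(CO[Si](c2ccccc2)(c2ccccc2)C(C)(C)C)CC[C@H]1O | intermediate
9 | (1R,2S,3S)-3-{[(tert-butyldiphenylsilyl)oxy]methyl}-2-(hydroxymethyl)-3-methylcyclopentan-1-ol | OC[C@@H]1[C@@](C)(CO[Si](c2ccccc2)(c2ccccc2)C(C)(C)C)CC[C@H]1O | intermediate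
10 | (1R,2S,3S)-3-{[(tert-butyldiphenylsilyl)oxy]methyl}-3-methyl-2-{[(triethylsilyl)oxy]methyl}cyclopentan-1-ol | CC[Si](CC)(CC)OC[C@@H]1[C@@](C)(CO[Si](c2ccccc2)(c2ccccc2)C(C)(C)C)CC[C@H]1O | intermediate
11 | (2S,3S)-3-{[(tert-butyldiphenylsilyl)oxy]methyl}-3-methyl-2-{[(triethylsilyl)oxy]methyl}cyclopentan-1-one | CC[Si](CC)(CC)OC[C@@H]1[C@@](C)(CO[Si](c2ccccc2)(c2ccccc2)C(C)(C)C)CCC1=O | intermediate
12 | 2-bromopropane | CC(C)Br | starting material
13 | (1R,2S,3S)-3-{[(tert-butyldiphenylsilyl)oxy]methyl}-3-methyl-1-(propan-2-yl)-2-{[(triethylsilyl)oxy]methyl}cyclopentan-1-ol | CC[Si](CC)(CC)OC[C@@H]1[C@@](C)(CO[Si](c2ccccc2)(c2ccccc2)C(C)(C)C)CC[C@@]1(O)C(C)C | intermediate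
14 | (1R,2S,3S)-3-{[(tert-butyldiphenylsilyl)oxy]methyl}-2-(hydroxymethyl)-3-methyl-1-(propan-2-yl)cyclopentan-1-ol | OC[C@@H]1[C@@](C)(CO[Si](c2ccccc2)(c2ccccc2)C(C)(C)C)CC[C@@]1(O)C(C)C | intermediate
15 | (1R,2S,5R)-2-{[(tert-butyldiphenylsilyl)oxy]methyl}-5-hydroxy-2-methyl-5-(propan-2-yl)cyclopentane-1-carbaldehyde | O=C[C@@H]1[C@@](C)(CO[Si](c2ccccc2)(c2ccccc2)C(C)(C)C)CC[C@@]1(O)C(C)C | intermediate
16 | 3-bromo-2-methylprop-1-ene | CC(=C)CBr | starting material
17 | (1R,2S,3S)-3-{[(tert-butyldiphenylsilyl)oxy]methyl}-2-[(1S)-1-hydroxy-3-methylbut-3-en-1-yl]-3-methyl-1-(propan-2-yl)cyclopentan-1-ol | CC(=C)C[C@H](O)[C@@H]1[C@@](C)(CO[Si](c2ccccc2)(c2ccccc2)C(C)(C)C)CC[C@@]1(O)C(C)C | intermediate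
18 | 4-methoxybenzoyl chloride | COc1ccc(cc1)C(Cl)=O | starting material
19 | (1S)-1-[(1S,2S,5R)-2-{[(tert-butyldiphenylsilyl)oxy]methyl}-5-hydroxy-2-methyl-5-(propan-2-yl)cyclopentyl]-3-methylbut-3-en-1-yl 4-methoxybenzoate | COc1ccc(cc1)C(=O)O[C@@H](CC(C)=C)[C@@H]1[C@@](C)(CO[Si](c2ccccc2)(c2ccccc2)C(C)(C)C)CC[C@@]1(O)C(C)C | intermediate
20 | (1S)-1-[(1S,2S,5R)-5-hydroxy-2-(hydroxymethyl)-2-methyl-5-(propan-2-yl)cyclopentyl]-3-methylbut-3-en-1-yl 4-methoxybenzoate | COc1ccc(cc1)C(=O)O[C@@H](CC(C)=C)[C@@H]1[C@@](C)(CO)CC[C@@]1(O)C(C)C | intermediate
21 | (1S)-1-[(1S,2S,5R)-2-formyl-5-hydroxy-2-methyl-5-(propan-2-yl)cyclopentyl]-3-methylbut-3-en-1-yl 4-methoxybenzoate | COc1ccc(cc1)C(=O)O[C@@H](CC(C)=C)[C@@H]1[C@@](C)(C=O)CC[C@@]1(O)C(C)C | intermediate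
22 | vinylmagnesium bromide | C=C[Mg]Br | starting material
23 | (1S)-1-[(1S,2S,5R)-5-hydroxy-2-(1-hydroxyprop-2-en-1-yl)-2-methyl-5-(propan-2-yl)cyclopentyl]-3-methylbut-3-en-1-yl 4-methoxybenzoate, both C10 epimers | COc1ccc(cc1)C(=O)O[C@@H](CC(C)=C)[C@@H]1[C@@](C)(C(O)C=C)CC[C@@]1(O)C(C)C | intermediate
24 | (3R,3aS,4S,8aS)-3,8-dihydroxy-6,8a-dimethyl-3-(propan-2-yl)-1,2,3,3a,4,5,8,8a-octahydroazulen-4-yl 4-methoxybenzoate, both C10 epimers | COc1ccc(C(=O)O[C@H]2CC(C)=CC(O)[C@@]3(C)CC[C@@](O)(C(C)C)[C@H]23)cc1 | intermediate
25 | (3R,3aS,4S,8aS)-3-hydroxy-6,8a-dimethyl-8-oxo-3-(propan-2-yl)-1,2,3,3a,4,5,8,8a-octahydroazulen-4-yl 4-methoxybenzoate | COc1ccc(C(=O)O[C@H]2CC(C)=CC(=O)[C@@]3(C)CC[C@@](O)(C(C)C)[C@H]23)cc1 | target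

## Step count and risk

Total steps: 18. Longest linear sequence: 18 steps (1 to 25); the route is linear, and 4, 12, 16, 18 and 22 enter as purchased reagents.

**Step 5 (key step).** The β-silyloxy group lowers the hydridic character of the C1–H bond, so insertion may be slow. Interception of the carbenoid by unreacted diazo compound (azine and carbene dimer formation) and insertion into the oxygen-activated C10–H bonds could then gain ground. The fallback leaves the diazo manifold and sets out from 5. Treatment with PhI(OAc)2 and KOH in MeOH should give the phenyliodonium ylide methyl (6S)-7-[(tert-butyldiphenylsilyl)oxy]-6-methyl-3-oxo-2-(phenyl-λ3-iodanylidene)heptanoate F1. Added slowly to Cu(acac)2 (divalent copper) in CH2Cl2, F1 transfers the same carbene with loss of iodobenzene and with no diazo compound present to trap it. The route is rejoined at 7.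

**Step 6.** The dynamic kinetic resolution may be incomplete: reduction of the hindered ketone could be slow, or discrimination between the C5 epimers could be insufficient if catalyst and resident C1 centre do not cooperate as expected, leaving a C5 mixture. The fallback sets C5 by equilibration at the ketone stage and sets out from 7.
- Exhaustive reduction with LiBH4 in THF/MeOH gives (3S)-3-{[(tert-butyldiphenylsilyl)oxy]methyl}-2-(hydroxymethyl)-3-methylcyclopentan-1-ol as a mixture at C4 and C5 F2.
- Primary silylation as in step 8 gives its triethylsilyl ether F3.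
- Dess–Martin oxidation gives the ketone as a C5 epimer mixture F4.
- Brief treatment with catalytic DBU equilibrates C5 through the enolate towards the isomer with the two silyloxymethyl arms trans; chromatography then gives 11, where the route is rejoined.

**Step 10.** Enolisation of the α-branched ketone, or β-hydride transfer from the secondary alkyl reagent (reduction instead of addition), may compete with C–C bond formation. The fallback sets out from 11. The 2-propenyl cerium reagent, made from isopropenylmagnesium bromide and CeCl3, has no transferable β-hydrogen and is smaller. It should give (1S,2S,3S)-3-{[(tert-butyldiphenylsilyl)oxy]methyl}-3-methyl-1-(prop-1-en-2-yl)-2-{[(triethylsilyl)oxy]methyl}cyclopentan-1-ol F5. Hydrogenation over Pd/C in EtOAc saturates the 1,1-disubstituted alkene to 13, which is hydrolysed with dilute HCl. The route is rejoined at 14.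

**Step 12.** Chelation of indium by the tertiary hydroxyl may be weak in the aqueous medium, which would erode facial selectivity at C6; the β-hydroxy aldehyde may also be lost through dehydration. The fallback replaces substrate control by reagent control and sets out from 15. (−)-B-(2-Methylallyl)diisopinocampheylborane, generated from (−)-B-methoxydiisopinocampheylborane and 2-methylallylmagnesium chloride in Et2O at −78 °C, adds to the Si face of aldehydes. Oxidative work-up with NaOH and H2O2 gives 17 directly, where the route is rejoined. No further compound is formed (F0).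

**Step 17.** Initiation at the vinyl carbinol next to the quaternary carbon may be slow and the 1,1-disubstituted alkene may engage poorly. Intermolecular cross-metathesis to dimers, and isomerisation of the allylic alcohol to an ethyl ketone by ruthenium hydrides, would then compete. The fallback closes ring B at C9–C10 without metathesis and sets out from 21.
- Me2AlCl in CH2Cl2 at −78 °C promotes an intramolecular carbonyl-ene reaction between the C10 aldehyde and the 2-methylallyl group, giving the exo-methylene alcohol (3R,3aS,4S,8aS)-3,8-dihydroxy-8a-methyl-6-methylidene-3-(propan-2-yl)decahydroazulen-4-yl 4-methoxybenzoate F6.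
- Dess–Martin oxidation gives the β,γ-unsaturated ketone (3R,3aS,4S,8aS)-3-hydroxy-8a-methyl-6-methylidene-8-oxo-3-(propan-2-yl)decahydroazulen-4-yl 4-methoxybenzoate F7.
- A catalytic amount of Et3N moves the exocyclic alkene into conjugation through the C9 dienol, and the route is rejoined at 25.

This path is second choice because the aryl ester can capture positive charge developing at C8, and because the last operation exposes the acyloxy enone to base.

## Further compounds

F1 | step 5 | methyl (6S)-7-[(tert-butyldiphenylsilyl)oxy]-6-methyl-3-oxo-2-(phenyl-λ3-iodanylidene)heptanoate (phenyliodonium ylide of 5) | COC(=O)[C-]([I+]c1ccccc1)C(=O)CC[C@H](C)CO[Si](c1ccccc1)(c1ccccc1)C(C)(C)C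
F2 | step 6 | (3S)-3-{[(tert-butyldiphenylsilyl)oxy]methyl}-2-(hydroxymethyl)-3-methylcyclopentan-1-ol, mixture at C4 and C5 | OCC1[C@@](C)(CO[Si](c2ccccc2)(c2ccccc2)C(C)(C)C)CCC1O
F3 | step 6 | (3S)-3-{[(tert-butyldiphenylsilyl)oxy]methyl}-3-methyl-2-{[(triethylsilyl)oxy]methyl}cyclopentan-1-ol, mixture at C4 and C5 | CC[Si](CC)(CC)OCC1[C@@](C)(CO[Si](c2ccccc2)(c2ccccc2)C(C)(C)C)CCC1O
F4 | step 6 | (3S)-3-{[(tert-butyldiphenylsilyl)oxy]methyl}-3-methyl-2-{[(triethylsilyl)oxy]methyl}cyclopentan-1-one, mixture at C5 | CC[Si](CC)(CC)OCC1[C@@](C)(CO[Si](c2ccccc2)(c2ccccc2)C(C)(C)C)CCC1=O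
F5 | step 10 | (1S,2S,3S)-3-{[(tert-butyldiphenylsilyl)oxy]methyl}-3-methyl-1-(prop-1-en-2-yl)-2-{[(triethylsilyl)oxy]methyl}cyclopentan-1-ol | CC[Si](CC)(CC)OC[C@@H]1[C@@](C)(CO[Si](c2ccccc2)(c2ccccc2)C(C)(C)C)CC[C@@]1(O)C(C)=C
F0 | step 12 | none | none
F6 | step 17 | (3R,3aS,4S,8aS)-3,8-dihydroxy-8a-methyl-6-methylidene-3-(propan-2-yl)decahydroazulen-4-yl 4-methoxybenzoate, both C10 epimers | COc1ccc(C(=O)O[C@H]2CC(=C)CC(O)[C@@]3(C)CC[C@@](O)(C(C)C)[C@H]23)cc1
F7 | step 17 | (3R,3aS,4S,8aS)-3-hydroxy-8a-methyl-6-methylidene-8-oxo-3-(propan-2-yl)decahydroazulen-4-yl 4-methoxybenzoate | COc1ccc(C(=O)O[C@H]2CC(=C)CC(=O)[C@@]3(C)CC[C@@](O)(C(C)C)[C@H]23)cc1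
A1 | alternative 1 | 2-diazo-1-{1-methyl-2-[2-methyl-5-(propan-2-yl)-5-(triethylsilyloxy)cyclopent-1-en-1-yl]cyclopropyl}ethan-1-one, acyl and cyclopentenyl groups cis | [N-]=[N+]=CC(=O)[C@@]1(C)C[C@H]1C2=C(C)CC[C@@]2(O[Si](CC)(CC)CC)C(C)C
A2 | alternative 1 | 6,8a-dimethyl-3-(propan-2-yl)-3-[(triethylsilyl)oxy]-2,3,5,8a-tetrahydroazulen-8(1H)-one (C5=C6 and C8=C9, C1 and C4 as in the target) | C12=CCC(C)=CC(=O)[C@@]1(C)CC[C@@]2(O[Si](CC)(CC)CC)C(C)C
A3 | alternative 2 | 3-methylcyclopent-2-en-1-one | CC1=CC(=O)CC1
A4 | alternative 2 | diisobutyl[1-(trimethylsilyl)ethenyl]aluminum | C=C([Si](C)(C)C)[Al](CC(C)C)CC(C)C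
A5 | alternative 2 | acetaldehyde | CC=O
A6 | alternative 2 | trans-2-(1-hydroxyethyl)-3-methyl-3-[1-(trimethylsilyl)ethenyl]cyclopentan-1-one | C[C@H](O)[C@@H]1[C@@](C)(C(=C)[Si](C)(C)C)CCC1=O
A7 | alternative 3 | 1-diazo-4-(2-methoxy-4-methylphenyl)butan-2-one | COc1cc(C)ccc1CCC(=O)C=[N+]=[N-]
A8 | alternative 3 | 8-methoxy-6-methyl-3,8a-dihydroazulen-1(2H)-one, single C5 enantiomer | O=C1CCC2=C(OC)C=C(C)C=C[C@@H]12
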